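Readings and results are simulated with constants of no real substance; noise was put on by code.

With the temperature fixed and Q held at 14 mM, we reckon in time, and in logarithms of what remains.

the same everywhere: Q 14 mM (held)
- alpha: J 0.060 M; run made earlier
- theta: J 0.86 M; run made earlier
- Friday's: J 0.25 M; time 3.0 min
- Saturday's: J 0.12 M; time 3.0 min
- Monday's: J 0.080 M; time 3.0 min
- Wednesday's: J 1.0 M; time 3.0 min
- Sunday's: J 0.50 M; time 3.0 min
- Thursday's: J 0.15 M; time 3.0 min

| run | time / s | G / % |
|---|---|---|
| alpha | 10.0 | 2.7 |
| alpha | 15.0 | 4.3 |
| alpha | 25.0 | 13.5 |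
| alpha | 40.0 | 22.9 |
| alpha | 50.0 | 26.8 |
| alpha | 80.0 | 42.6 |
| alpha | 90.0 | 46.6 |
| theta | 10.0 | 0.8 |
| theta | 12.0 | 0 |
| theta | 15.0 | 1.8 |
| theta | 25.0 | 0.3 |
| theta | 40.0 | 2.5 |
| theta | 60.0 | 4.3 |
| theta | 90.0 | 6.6 |

(each reading ± 1 percentage point)

* ranking by amount of G, in percent of the J charged, from high to low, at 3.0 min (Friday's / Saturday's / Monday's / Wednesday's / Sunday's / Thursday's)
* the amount of G, in percent of the J charged of the flask you put first, at 3.0 min
* the amount of G, in percent of the J charged of the flask you put last, at 3.0 min

- given per volume of solution although it is solid: J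
- at the start none of J is in solution
- at the start none of Q is in solution
- what has only dissolved of J counts as not reacted

The last alpha reading shows 46.6% as G. We take the remaining 53.4% as unconverted J, which is 0.272 of a decade in 90.0 s:

T = 90.0 s / 0.272 = 330 s

We call T the decade time: the time in which unconverted J falls by a factor of 10. It is a reading, with that run's scatter, and it treats the loss of dissolved J as pseudo-first-order at this Q. Monday's flask at 3.0 min then has:

unconverted J = 28.5%, G = 71.5%

This link is weak, since it gives one percentage whatever the charge. Yet theta, with 0.86 M of J, reached 6.6% at 90.0 s, less than alpha's 46.6%. Theta's G grows steadily, as if dissolved J stood at a ceiling S, so we reforge the link with r, theta's mean rate of making G up to its last reading, itself a reading with that run's scatter: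

r = 0.631 mM s⁻¹

S = r T / ln(10) = 0.0905 M

Monday's 0.080 M lies below S, so its figure stands. Wednesday's 1.0 M lies above S, so we let it make G at r:

G = r t / charge = 11.4%

Ranking the flasks from small charge to large puts Monday's first and Wednesday's last, and we commit to 71.5% and 11.4%.

The forecast gave Monday's > Saturday's > Thursday's > Friday's > Sunday's > Wednesday's, with 71.5% and 11.2%, the second a little under our 11.4%, reading that “solid J keeps the solution saturated”.

The flasks gave Monday's > Saturday's > Thursday's > Friday's > Sunday's > Wednesday's, with 66.3% and 10.2%.

    J ⇌ X, rate k1*(cs1 - [X]) while solid is left; crystals form when [X] > cs1 (solubility = 0.150 M, k = 0.0348 s⁻¹)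
    X + E → G (k = 0.714 M⁻¹ s⁻¹)
    E → Z (k = 0.0196 s⁻¹)
    2 J → D (k = 0.175 M⁻¹ s⁻¹)
    Q ⇌ E, rate k5*(csat - [E]) (kL = 0.230 s⁻¹)

Monday's flask ended 5.2 percentage points under our figure. In Monday's flask the midpoint of the turnover up to 3.0 min came at 0.127 min for the dissolving of J, sooner than the 1.14 min for the passing of X + E into G. Monday's flask held D at 12.8% at 1.50 min and at 12.8% at 3.00 min, while X fell from 45.3% to 21.0%. For Monday's read at 80 s, T gives 42.8% of G. Monday's flask at that time holds 38.0% of G, with 49.2% as X and 12.8% as D.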